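**Retrosynthetic overview**
1. Target 25 ⇒ pyranone 5 + one CH2 + acylphloroglucinol 22. The methylene bridge is made last: Mannich aminomethylation of 5 with Eschenmoser's salt, loss of Me2NH, and intermolecular Michael addition of 22 to the resulting 3-methylidene-pyrandione.
2. Pyranone 5 ⇒ diketo ester 4 ⇒ dianion of methyl 3-oxopentanoate + propanoyl Weinreb amide (Claisen-type acylation, then lactonisation).
3. Arene 22 ⇒ bis-MOM ketone 21 ⇒ ortho-lithiated 19 + Weinreb amide 15. Arene 19 ⇒ bis-MOM ether 17 by lithiation between the two OMOM groups and prenylation; the mirror symmetry of 19 removes any regiochemical choice in the second lithiation.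
4. Amide 15 ⇒ (R)-2-methylbutanoic acid ⇒ Evans methylation of the N-butanoyl derivative of (R)-4-benzyl-2-oxazolidinone, which sets the only stereocentre.
5. Rings: the benzene ring is bought (5-methoxyresorcinol); the only ring formed is the 2-pyranone (step 2), before the fragments are joined.

Assumption: the single stereocentre of the given SMILES is read as (R) at C2 of the 2-methylbutanoyl group, and the target is taken as the 4-hydroxy-2-pyranone tautomer drawn.

**Step 1**
Reactants: 1 methyl 3-oxopentanoate; 2 N-methoxy-N-methylpropanamide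
Product: 4 methyl 4-methyl-3,5-dioxoheptanoate, via sodium lithium dienolate dianion 3 (not isolated)
Conditions: NaH (1.1 equiv), THF, 0 °C; n-BuLi (1.05 equiv), 0 °C; then 2, −78 → 0 °C; 1 M HCl quench
Reagents that add atoms: none
Why: Claisen-type γ-acylation, in which the more reactive terminal carbanion of the β-keto ester dianion attacks the Weinreb amide and the stable tetrahedral chelate prevents over-addition.

**Step 2**
Reactants: 4 methyl 4-methyl-3,5-dioxoheptanoate
Product: 5 6-ethyl-4-hydroxy-5-methyl-2H-pyran-2-one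
Conditions: DBU (1.5 equiv), toluene, reflux; then 1 M HCl
Reagents that add atoms: none
Why: DBU-promoted lactonisation (intramolecular transesterification) of the C5 enol oxygen onto the methyl ester gives the stabilised 4-hydroxy-2-pyranone with loss of methanol.

**Step 3**
Reactants: 6 (4R)-4-benzyl-1,3-oxazolidin-2-one; 7 butanoyl chloride
Product: 9 (4R)-4-benzyl-3-butanoyl-1,3-oxazolidin-2-one, via N-lithio oxazolidinone 8 (not isolated)
Conditions: n-BuLi (1.05 equiv), THF, −78 °C; then 7, −78 → 0 °C
Reagents that add atoms: none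
Why: N-acylation of the lithiated oxazolidinone with an acid chloride is the standard Evans imide formation and leaves the C4 stereocentre untouched.

**Step 4**
Reactants: 9 (4R)-4-benzyl-3-butanoyl-1,3-oxazolidin-2-one
Product: 11 (4R)-4-benzyl-3-[(2R)-2-methylbutanoyl]-1,3-oxazolidin-2-one, via sodium Z-enolate 10 (not isolated)
Conditions: NaN(SiMe3)2 (1.1 equiv), THF, −78 °C; MeI (5 equiv), −78 → −40 °C; chromatography/recrystallisation to remove the minor diastereomer
Reagents that add atoms: iodomethane, CI
Why: Evans asymmetric alkylation, in which the chelated sodium Z-enolate is methylated on the face opposite the C4 benzyl group, so the (R)-auxiliary gives the (R)-2-methylbutanoyl centre (dr about 10:1 before purification).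

**Step 5**
Reactants: 11 (4R)-4-benzyl-3-[(2R)-2-methylbutanoyl]-1,3-oxazolidin-2-one
Product: 13 (2R)-2-methylbutanoic acid, via lithium percarboxylate 12 (not isolated)
Conditions: LiOH·H2O (2 equiv), 30% H2O2 (4 equiv), THF/H2O 3:1, 0 °C; aq Na2SO3; extract auxiliary; HCl to pH 2, extract with Et2O
Reagents that add atoms: hydrogen peroxide, OO
Why: Hydroperoxide-mediated exocyclic imide cleavage (LiOOH hydrolysis) removes the auxiliary without epimerising the α-centre, and sulfite reduces the percarboxylate to the acid.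

**Step 6**
Reactants: 13 (2R)-2-methylbutanoic acid
Product: 15 (2R)-N-methoxy-N,2-dimethylbutanamide, via acyl imidazole 14 (not isolated)
Conditions: CDI (1.1 equiv), CH2Cl2, 0 °C → rt; then MeNHOMe·HCl (1.2 equiv), rt
Reagents that add atoms: N,O-dimethylhydroxylamine hydrochloride, CNOC.Cl
Why: Amide coupling through the acyl imidazole gives the Weinreb amide under near-neutral conditions that do not enolise the α-stereocentre.

**Step 7**
Reactants: 16 5-methoxybenzene-1,3-diol (5-methoxyresorcinol)
Product: 17 1-methoxy-3,5-bis(methoxymethoxy)benzene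
Conditions: MOMCl (2.5 equiv), i-Pr2NEt (3 equiv), CH2Cl2, 0 °C → rt
Reagents that add atoms: chloromethyl methyl ether, COCCl
Why: Williamson-type O-alkylation of both phenols installs MOM acetals that are base-stable and strong ortho-directing groups.

**Step 8**
Reactants: 17 1-methoxy-3,5-bis(methoxymethoxy)benzene
Product: 19 5-methoxy-1,3-bis(methoxymethoxy)-2-(3-methylbut-2-en-1-yl)benzene, via aryllithium 18 (not isolated)
Conditions: n-BuLi (1.1 equiv), THF, 0 °C → rt, 1 h; CuI (10 mol %), −78 °C; prenyl bromide, −78 °C → rt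
Reagents that add atoms: prenyl bromide (1-bromo-3-methylbut-2-ene), CC(C)=CCBr
Why: Directed ortho-metalation occurs at the carbon flanked by both OMOM groups, and CuI-catalysed SN2 allylation with prenyl bromide gives the linear prenyl arene, whose two remaining ring positions are equivalent by symmetry.

**Step 9**
Reactants: 19 5-methoxy-1,3-bis(methoxymethoxy)-2-(3-methylbut-2-en-1-yl)benzene; 15 (2R)-N-methoxy-N,2-dimethylbutanamide
Product: 21 (2R)-1-[6-methoxy-2,4-bis(methoxymethoxy)-3-(3-methylbut-2-en-1-yl)phenyl]-2-methylbutan-1-one, via aryllithium 20 (not isolated)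
Conditions: 19 (1.2 equiv), n-BuLi (1.15 equiv), TMEDA, THF, −20 → 0 °C; then 15 (1.0 equiv), −78 → 0 °C; sat. aq NH4Cl at −78 °C
Reagents that add atoms: none
Why: A second directed ortho-metalation at the only remaining type of ring C–H (between OMe and OMOM) followed by Weinreb ketone synthesis gives the aryl ketone, the (R)-centre being carried in from 15 and protected from enolisation because the tetrahedral chelate collapses only on quench.

**Step 10**
Reactants: 21 (2R)-1-[6-methoxy-2,4-bis(methoxymethoxy)-3-(3-methylbut-2-en-1-yl)phenyl]-2-methylbutan-1-one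
Product: 22 (2R)-1-[2,4-dihydroxy-6-methoxy-3-(3-methylbut-2-en-1-yl)phenyl]-2-methylbutan-1-one
Conditions: 3 M aq HCl/MeOH 1:5, rt (40 °C if slow)
Reagents that add atoms: none
Why: Acid-catalysed acetal methanolysis removes both MOM groups under conditions chosen to be too mild to cyclise the ortho-prenyl phenol to a chroman or to enolise the hindered, hydrogen-bonded aryl ketone.

**Step 11**
Reactants: 5 6-ethyl-4-hydroxy-5-methyl-2H-pyran-2-one; 22 (2R)-1-[2,4-dihydroxy-6-methoxy-3-(3-methylbut-2-en-1-yl)phenyl]-2-methylbutan-1-one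
Product: 25 3-{[2,4-dihydroxy-6-methoxy-5-[(2R)-2-methylbutanoyl]-3-(3-methylbut-2-en-1-yl)phenyl]methyl}-6-ethyl-4-hydroxy-5-methyl-2H-pyran-2-one (target), via pyranone Mannich base hydroiodide 23 (not isolated), via 3-methylidenepyran-2,4-dione 24 (not isolated)
Conditions: 5 (1.2 equiv), CH2=NMe2+ I− (1.2 equiv), MeCN, rt, 1 h; then 22 (1.0 equiv), 60 °C
Reagents that add atoms: Eschenmoser's salt (N,N-dimethylmethyleneiminium iodide), C=[N+](C)C.[I-]
Why: Mannich reaction at the nucleophilic pyranone C3, thermal loss of dimethylamine to the 3-methylidene-pyran-2,4-dione and intermolecular Michael addition of the single free ring carbon of 22 form the methylene bridge without creating a stereocentre or touching the (R)-centre.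

**Compound list**
1 | methyl 3-oxopentanoate | CCC(=O)CC(=O)OC | starting material
2 | N-methoxy-N-methylpropanamide | CCC(=O)N(C)OC | starting material
3 | sodium lithium dienolate (dianion) of methyl 3-oxopentanoate | CC=C([O-])C=C([O-])OC.[Na+].[Li+] | intermediate (not isolated)
4 | methyl 4-methyl-3,5-dioxoheptanoate | CCC(=O)C(C)C(=O)CC(=O)OC | intermediate
5 | 6-ethyl-4-hydroxy-5-methyl-2H-pyran-2-one | CCc1oc(=O)cc(O)c1C | intermediate
6 | (4R)-4-benzyl-1,3-oxazolidin-2-one | O=C1N[C@H](Cc2ccccc2)CO1 | starting material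
7 | butanoyl chloride | CCCC(=O)Cl | starting material
8 | lithium salt of (4R)-4-benzyl-1,3-oxazolidin-2-one | [Li+].O=C1[N-][C@H](Cc2ccccc2)CO1 | intermediate (not isolated)
9 | (4R)-4-benzyl-3-butanoyl-1,3-oxazolidin-2-one | CCCC(=O)N1[C@H](Cc2ccccc2)COC1=O | intermediate
10 | sodium Z-enolate of 9 | [Na+].CC/C=C(\[O-])N1[C@H](Cc2ccccc2)COC1=O | intermediate (not isolated)
11 | (4R)-4-benzyl-3-[(2R)-2-methylbutanoyl]-1,3-oxazolidin-2-one | CC[C@@H](C)C(=O)N1[C@H](Cc2ccccc2)COC1=O | intermediate
12 | lithium (2R)-2-methylbutaneperoxoate | [Li+].CC[C@@H](C)C(=O)O[O-] | intermediate (not isolated)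
13 | (2R)-2-methylbutanoic acid | CC[C@@H](C)C(=O)O | intermediate
14 | 1-[(2R)-2-methylbutanoyl]imidazole | CC[C@@H](C)C(=O)n1ccnc1 | intermediate (not isolated)
15 | (2R)-N-methoxy-N,2-dimethylbutanamide | CC[C@@H](C)C(=O)N(C)OC | intermediate
16 | 5-methoxybenzene-1,3-diol | COc1cc(O)cc(O)c1 | starting material
17 | 1-methoxy-3,5-bis(methoxymethoxy)benzene | COCOc1cc(OC)cc(OCOC)c1 | intermediate
18 | [4-methoxy-2,6-bis(methoxymethoxy)phenyl]lithium | [Li]c1c(OCOC)cc(OC)cc1OCOC | intermediate (not isolated)
19 | 5-methoxy-1,3-bis(methoxymethoxy)-2-(3-methylbut-2-en-1-yl)benzene | COCOc1cc(OC)cc(OCOC)c1CC=C(C)C | intermediate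
20 | [6-methoxy-2,4-bis(methoxymethoxy)-3-(3-methylbut-2-en-1-yl)phenyl]lithium | [Li]c1c(OC)cc(OCOC)c(CC=C(C)C)c1OCOC | intermediate (not isolated)
21 | (2R)-1-[6-methoxy-2,4-bis(methoxymethoxy)-3-(3-methylbut-2-en-1-yl)phenyl]-2-methylbutan-1-one | CC[C@@H](C)C(=O)c1c(OC)cc(OCOC)c(CC=C(C)C)c1OCOC | intermediate
22 | (2R)-1-[2,4-dihydroxy-6-methoxy-3-(3-methylbut-2-en-1-yl)phenyl]-2-methylbutan-1-one | CC[C@@H](C)C(=O)c1c(OC)cc(O)c(CC=C(C)C)c1O | intermediate
23 | 3-[(dimethylamino)methyl]-6-ethyl-4-hydroxy-5-methyl-2H-pyran-2-one hydroiodide | CCc1oc(=O)c(C[NH+](C)C)c(O)c1C.[I-] | intermediate (not isolated)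
24 | 6-ethyl-5-methyl-3-methylidene-2H-pyran-2,4(3H)-dione | CCC1=C(C)C(=O)C(=C)C(=O)O1 | intermediate (not isolated)
25 | 3-{[2,4-dihydroxy-6-methoxy-5-[(2R)-2-methylbutanoyl]-3-(3-methylbut-2-en-1-yl)phenyl]methyl}-6-ethyl-4-hydroxy-5-methyl-2H-pyran-2-one | CCc1oc(=O)c(Cc2c(O)c(CC=C(C)C)c(O)c(C(=O)[C@H](C)CC)c2OC)c(O)c1C | target

**Totals**
Total step count: 11. Longest linear sequence: 7 steps (steps 3, 4, 5, 6, 9, 10, 11).

**Steps most likely to fail, with fallbacks**

The first is step 9, where a hindered, doubly ortho-substituted aryllithium must add to an α-branched Weinreb amide and may instead give slow addition or proton transfer. The fallback sets out from 19 and 15 and replaces the acyl substitution by a carbonyl addition followed by oxidation. Amide 15 is reduced with LiAlH4 (Et2O, −40 → 0 °C) to (2R)-2-methylbutanal F1, which is used at once as its dried ethereal solution. Aryllithium 20, generated from 19 as before, adds to F1 at −78 °C to give the carbinol (2R)-1-[6-methoxy-2,4-bis(methoxymethoxy)-3-(3-methylbut-2-en-1-yl)phenyl]-2-methylbutan-1-ol F2 (both C1 epimers). Buffered Dess–Martin periodinane oxidation (NaHCO3, CH2Cl2, 0 °C) then comes back to the route at ketone 21.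

The second is step 10, where Brønsted acid may cyclise the prenyl group onto a neighbouring phenol (chroman formation) or slowly erode the α-stereocentre. The fallback sets out from 21 and avoids protic acid altogether by a trans-protection. Me3SiOTf with 2,2'-bipyridyl (MeCN, 0 °C) converts both aryl MOM ethers into aryl silyl ethers, giving (2R)-1-[6-methoxy-3-(3-methylbut-2-en-1-yl)-2,4-bis(trimethylsilyloxy)phenyl]-2-methylbutan-1-one F3. Addition of water at rt hydrolyses the labile aryl silyl ethers and comes back to the route at 22.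

The third is step 11, where the methylidene-pyrandione 24 may be trapped too slowly by the acyl-deactivated arene and be lost to self-condensation. The fallback sets out from 22 and reverses the roles of the two partners. Compound 22 is aminomethylated at its single free ring carbon with Eschenmoser's salt (CH2Cl2, rt, then aq NaHCO3) to give the isolable Mannich base (2R)-1-[3-[(dimethylamino)methyl]-4,6-dihydroxy-2-methoxy-5-(3-methylbut-2-en-1-yl)phenyl]-2-methylbutan-1-one F4. Heating F4 with pyranone 5 (dioxane, 90 °C) expels dimethylamine to give the ortho-quinone methide 3-hydroxy-5-methoxy-6-methylidene-4-[(2R)-2-methylbutanoyl]-2-(3-methylbut-2-en-1-yl)cyclohexa-2,4-dien-1-one F5. This is captured in a Michael addition by C3 of 5 and comes back to the route at target 25.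

**Further compounds**
F1 | step 9 | (2R)-2-methylbutanal | CC[C@@H](C)C=O
F2 | step 9 | (2R)-1-[6-methoxy-2,4-bis(methoxymethoxy)-3-(3-methylbut-2-en-1-yl)phenyl]-2-methylbutan-1-ol (both C1 epimers) | CC[C@@H](C)C(O)c1c(OC)cc(OCOC)c(CC=C(C)C)c1OCOC
F3 | step 10 | (2R)-1-[6-methoxy-3-(3-methylbut-2-en-1-yl)-2,4-bis(trimethylsilyloxy)phenyl]-2-methylbutan-1-one | CC[C@@H](C)C(=O)c1c(OC)cc(O[Si](C)(C)C)c(CC=C(C)C)c1O[Si](C)(C)C
F4 | step 11 | (2R)-1-[3-[(dimethylamino)methyl]-4,6-dihydroxy-2-methoxy-5-(3-methylbut-2-en-1-yl)phenyl]-2-methylbutan-1-one | CC[C@@H](C)C(=O)c1c(OC)c(CN(C)C)c(O)c(CC=C(C)C)c1O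
F5 | step 11 | 3-hydroxy-5-methoxy-6-methylidene-4-[(2R)-2-methylbutanoyl]-2-(3-methylbut-2-en-1-yl)cyclohexa-2,4-dien-1-one | CC[C@@H](C)C(=O)C1=C(OC)C(=C)C(=O)C(CC=C(C)C)=C1O
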